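**Plan**

- Cuts: the three phenols are masked as allyl ethers. C5–O and C7–O go back to C–F. Ring C is cut at C3–C4 and O1–C8a, the ketone at C2–C1' (aryl–carbonyl), and the prenyl group at C5'–CH2.
- Enabling feature: in ring A the oxygens on C8a (O1) and C5 stand ortho, and the oxygen on C7 para, to C4a, the carbon bearing the C4 carbonyl. All three C–O bonds can therefore be written as carbonyl-activated C–F bonds of one symmetric 2,4,6-trifluorobenzoyl group.
- Forward: rings A and B are bought as arenes. Ring B is prenylated (ether, semihydrogenation, Claisen), allylated and acylated to the α-methoxy ketone. Ring C, the only ring built, closes in the flask in which the two halves are joined. Fluoride-to-allyloxy exchange and one deallylation finish the route.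
- Stereochemistry: the target has no stereocentre, and its only non-aromatic alkene (C=CMe2 of the prenyl group) has no E/Z isomers, so nothing has to be set.

Key step: step 7

Conventions: flavone numbering is used; prenyl = 3-methylbut-2-en-1-yl, allyl = prop-2-en-1-yl.

Assumption: in the twofold fluoride exchange the C7 fluoride is taken to leave first. Both positions end as allyl ethers, so the order does not affect the product.

**Step 1**
Reactants: 1 4-bromo-2-methoxyphenol; 2 3-chloro-3-methylbut-1-yne
Product: 3 4-bromo-2-methoxy-1-[(2-methylbut-3-yn-2-yl)oxy]benzene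
Conditions: DBU, CuCl2 (cat.), MeCN, 0 °C → rt
Reagents that add atoms: none
Why: Copper-catalysed propargylic substitution, in which the phenoxide attacks the copper allenylidene formed from the tertiary propargyl chloride, should form the hindered tertiary ether at a temperature too low for propargyl Claisen rearrangement to a chromene.

**Step 2**
Reactants: 3 4-bromo-2-methoxy-1-[(2-methylbut-3-yn-2-yl)oxy]benzene
Product: 4 4-bromo-2-methoxy-1-[(2-methylbut-3-en-2-yl)oxy]benzene
Conditions: H2 (1 atm), Pd/CaCO3 poisoned with Pb(OAc)2, quinoline, EtOAc, rt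
Reagents that add atoms: none
Why: Lindlar semihydrogenation should stop at the terminal alkene because the poisoned palladium surface binds alkynes far better than alkenes, and at one atmosphere it leaves the aryl bromide alone.

**Step 3**
Reactants: 4 4-bromo-2-methoxy-1-[(2-methylbut-3-en-2-yl)oxy]benzene
Product: 5 4-bromo-2-methoxy-6-prenylphenol
Conditions: PhNEt2, 140 °C
Reagents that add atoms: none
Why: In this aromatic Claisen rearrangement the [3,3] shift inverts the 1,1-dimethylallyl unit into a prenyl group at C6, the only ortho carbon that bears hydrogen and can rearomatise, while bromine blocks the para position and the basic solvent suppresses acid-induced loss of isoprene.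

**Step 4**
Reactants: 5 4-bromo-2-methoxy-6-prenylphenol
Product: 6 2-(allyloxy)-5-bromo-1-methoxy-3-prenylbenzene
Conditions: allyl bromide, K2CO3, DMF, rt
Reagents that add atoms: allyl bromide, C=CCBr
Why: This Williamson ether synthesis uses allyl so that the 4'-oxygen carries the same group later placed on C5 and C7, which lets all three be removed in one neutral step and spares the acid-sensitive ortho-prenylphenol.

**Step 5**
Reactants: 7 methoxyacetyl chloride
Product: 8 N,2-dimethoxy-N-methylacetamide
Conditions: MeNH(OMe)·HCl, Et3N, CH2Cl2, 0 °C → rt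
Reagents that add atoms: N,O-dimethylhydroxylamine hydrochloride, CNOC.Cl
Why: Weinreb amide formation by N-acylation of the hydroxylamine with a reactive acid chloride is routine, and the ether oxygen does not interfere.

**Step 6**
Reactants: 6 2-(allyloxy)-5-bromo-1-methoxy-3-prenylbenzene; 8 N,2-dimethoxy-N-methylacetamide
Product: 11 1-[4-(allyloxy)-3-methoxy-5-prenylphenyl]-2-methoxyethanone, via aryllithium 9 (not isolated), via lithium hemiaminal adduct 10 (not isolated)
Conditions: n-BuLi (1.05 equiv), THF, −78 °C; then 8, −78 → 0 °C; aq NH4Cl
Reagents that add atoms: none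
Why: Bromine–lithium exchange at −78 °C outruns attack on the allyl ether or deprotonation of the benzylic-allylic CH2, and the Weinreb ketone synthesis stops at the ketone because the chelated adduct 10 collapses only on aqueous quench.

**Step 7**
Reactants: 11 1-[4-(allyloxy)-3-methoxy-5-prenylphenyl]-2-methoxyethanone; 12 2,4,6-trifluorobenzoyl chloride
Product: 15 4'-(allyloxy)-5,7-difluoro-3,3'-dimethoxy-5'-prenylflavone, via lithium enolate 13 (not isolated), via lithium diketonate 14 (not isolated)
Conditions: LiN(SiMe3)2 (2.2 equiv), THF, −78 °C; 12 (1.0 equiv), −78 → 0 °C; then DMPU, 65 °C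
Reagents that add atoms: none
Why: LiN(SiMe3)2 converts 11 into the chelated Z lithium enolate 13, whose carbon attacks acid chloride 12 (C3–C4), and the second equivalent of base immediately deprotonates the far more acidic 2-methoxy-1,3-diketone to diketonate 14, which shields it from further acylation. Once DMPU loosens the lithium chelate and the mixture is warmed, the oxygen on C2 of 14 adds to the adjacent C–F carbon, the β-position of a vinylogous acyl fluoride, and the Meisenheimer-type adduct expels fluoride as LiF (O1–C8a). This is the known tandem enolate C-acylation and intramolecular SNAr of 2-fluorobenzoyl chlorides that leads to chromones, flavones and 4-quinolones. Ring C closes as a six-membered ring by a formal 6-endo-trig addition–elimination (both C8a and C4a of the attacked π bond lie in the new ring), and no stereocentre is formed. C- over O-acylation is required and is favoured by the tightly bound lithium counter-ion in THF and by the excess base, which also allows any enol ester to pass its acyl group on to remaining enolate. Ortho over para fluoride displacement is required and is fixed by geometry, since only an ortho C–F lies within reach of the enolate oxygen, and the symmetry of the trifluoroaryl group makes the two ortho fluorides equivalent, while the amide base is too hindered to attack the C5 and C7 fluorides.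

**Step 8**
Reactants: 15 4'-(allyloxy)-5,7-difluoro-3,3'-dimethoxy-5'-prenylflavone
Product: 17 5,7,4'-tris(allyloxy)-3,3'-dimethoxy-5'-prenylflavone, via 7-allyloxy-5-fluoroflavone 16 (not isolated)
Conditions: allyl alcohol (5 equiv), NaH (4 equiv), THF, 0 °C; then 15, 0 → 60 °C
Reagents that add atoms: allyl alcohol, C=CCO
Why: In this twofold nucleophilic aromatic substitution (SNAr) both fluorides stand ortho or para to the C4 carbonyl, and each displacement leaves a neutral aryl ether rather than a phenoxide, so ring A should stay electrophilic enough for the second exchange.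

**Step 9**
Reactants: 17 5,7,4'-tris(allyloxy)-3,3'-dimethoxy-5'-prenylflavone
Product: 18 dodoviscin J (5,7,4'-trihydroxy-3,3'-dimethoxy-5'-prenylflavone)
Conditions: Pd(PPh3)4 (cat.), morpholine (excess), THF, rt; pH 5 buffer work-up
Reagents that add atoms: none
Why: In this Tsuji–Trost-type deallylation zerovalent palladium ionises each aryl allyl ether to a π-allyl complex and a phenoxide and morpholine traps the allyl unit irreversibly before ring A can be C-allylated, while the C-bound prenyl group (no leaving group) and the methyl ethers are untouched under these neutral conditions.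

**Compound list**

| No. | Name | SMILES | Role |
|---|---|---|---|
| 1 | 4-bromo-2-methoxyphenol | COc1cc(Br)ccc1O | starting material |
| 2 | 3-chloro-3-methylbut-1-yne | C#CC(C)(C)Cl | starting material |
| 3 | 4-bromo-2-methoxy-1-[(2-methylbut-3-yn-2-yl)oxy]benzene | COc1cc(Br)ccc1OC(C)(C)C#C | intermediate |
| 4 | 4-bromo-2-methoxy-1-[(2-methylbut-3-en-2-yl)oxy]benzene | COc1cc(Br)ccc1OC(C)(C)C=C | intermediate |
| 5 | 4-bromo-2-methoxy-6-prenylphenol | COc1cc(Br)cc(CC=C(C)C)c1O | intermediate |
| 6 | 2-(allyloxy)-5-bromo-1-methoxy-3-prenylbenzene | COc1cc(Br)cc(CC=C(C)C)c1OCC=C | intermediate |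
| 7 | methoxyacetyl chloride | COCC(=O)Cl | starting material |
| 8 | N,2-dimethoxy-N-methylacetamide | COCC(=O)N(C)OC | intermediate |
| 9 | [4-(allyloxy)-3-methoxy-5-prenylphenyl]lithium (not isolated) | [Li]c1cc(OC)c(OCC=C)c(CC=C(C)C)c1 | intermediate |
| 10 | lithium hemiaminal adduct of 9 and 8 (racemic, not isolated) | [Li+].[O-]C(COC)(N(C)OC)c1cc(OC)c(OCC=C)c(CC=C(C)C)c1 | intermediate |
| 11 | 1-[4-(allyloxy)-3-methoxy-5-prenylphenyl]-2-methoxyethanone | COCC(=O)c1cc(OC)c(OCC=C)c(CC=C(C)C)c1 | intermediate |
| 12 | 2,4,6-trifluorobenzoyl chloride | O=C(Cl)c1c(F)cc(F)cc1F | starting material |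
| 13 | Z lithium enolate of 11 (not isolated) | [Li+].[O-]/C(=C\OC)c1cc(OC)c(OCC=C)c(CC=C(C)C)c1 | intermediate |
| 14 | lithium enolate of 1-[4-(allyloxy)-3-methoxy-5-prenylphenyl]-2-methoxy-3-(2,4,6-trifluorophenyl)propane-1,3-dione (not isolated) | [Li+].[O-]C(=C(OC)C(=O)c1c(F)cc(F)cc1F)c1cc(OC)c(OCC=C)c(CC=C(C)C)c1 | intermediate |
| 15 | 4'-(allyloxy)-5,7-difluoro-3,3'-dimethoxy-5'-prenylflavone | COc1cc(-c2oc3cc(F)cc(F)c3c(=O)c2OC)cc(CC=C(C)C)c1OCC=C | intermediate |
| 16 | 7,4'-bis(allyloxy)-5-fluoro-3,3'-dimethoxy-5'-prenylflavone (not isolated) | COc1cc(-c2oc3cc(OCC=C)cc(F)c3c(=O)c2OC)cc(CC=C(C)C)c1OCC=C | intermediate |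
| 17 | 5,7,4'-tris(allyloxy)-3,3'-dimethoxy-5'-prenylflavone | COc1cc(-c2oc3cc(OCC=C)cc(OCC=C)c3c(=O)c2OC)cc(CC=C(C)C)c1OCC=C | intermediate |
| 18 | dodoviscin J | COc1cc(-c2oc3cc(O)cc(O)c3c(=O)c2OC)cc(CC=C(C)C)c1O | target |

Total step count: 9
Longest linear sequence: 8 (steps 1–4 and 6–9; step 5 is a one-step side branch)

**Steps most likely to fail**

**Step 7.** The enolate may be acylated on oxygen, the amide base may consume the acid chloride, or the tightly chelated lithium diketonate may be slow to displace fluoride. The fallback forms the same two bonds separately and removes the O/C ambiguity.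
- It sets out from 11, whose lithium enolate (LiN(SiMe3)2, 1.05 equiv, THF, −78 °C) is added to purchased 2,4,6-trifluorobenzaldehyde F1 and quenched cold with AcOH, giving the aldol adduct F2.
- Dess–Martin periodinane (CH2Cl2, NaHCO3, rt) oxidises it to the free 2-methoxy-1,3-diketone F3.
- K2CO3 in MeCN at reflux closes ring C by the same ortho-fluoride displacement, and the route is rejoined at 15.

**Step 8.** The exchange may stall after the first displacement, because the new alkoxy group feeds electron density into ring A. Alternatively, alkoxide may add at C2 and open ring C. The fallback brings the C5 and C7 oxygens in before the ring closure, so the flavone never meets an alkoxide.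
- Purchased 5-fluororesorcinol F4 is bis-allylated (allyl bromide, K2CO3, DMF) to 1,3-bis(allyloxy)-5-fluorobenzene F5.
- Vilsmeier–Haack formylation (POCl3, DMF) at the carbon between fluorine and an allyloxy group gives 2,4-bis(allyloxy)-6-fluorobenzaldehyde F6.
- Pinnick oxidation (NaClO2, NaH2PO4, 2-methyl-2-butene) gives 2,4-bis(allyloxy)-6-fluorobenzoic acid F7.
- 1-Chloro-N,N,2-trimethylprop-1-en-1-amine under neutral conditions gives 2,4-bis(allyloxy)-6-fluorobenzoyl chloride F8.
- The fallback sets out from 11, which is acylated with F8 under the protocol of step 7. The resulting lithium diketonate F9 displaces its single ortho fluoride on longer heating in THF/DMPU, and the route is rejoined at 17.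

**Step 3.** The tertiary allyl ether may fragment with loss of isoprene back to the phenol, or the product may change further on heating (abnormal Claisen rearrangement, cyclisation onto the phenol). The fallback builds the prenyl group by metathesis rather than from a tertiary ether.
- It sets out from 1, which is allylated (allyl bromide, K2CO3, acetone) to 1-(allyloxy)-4-bromo-2-methoxybenzene F10.
- The robust primary allyl ether undergoes Claisen rearrangement (PhNEt2, about 200 °C) to 2-allyl-4-bromo-6-methoxyphenol F11.
- Cross-metathesis with excess 2-methyl-2-butene (second-generation Grubbs catalyst, CH2Cl2, 40 °C) converts allyl into prenyl, and the route is rejoined at 5.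

**Further compounds**

F1 | step 7 | 2,4,6-trifluorobenzaldehyde (purchased) | O=Cc1c(F)cc(F)cc1F
F2 | step 7 | 1-[4-(allyloxy)-3-methoxy-5-prenylphenyl]-3-hydroxy-2-methoxy-3-(2,4,6-trifluorophenyl)propan-1-one (racemic mixture of diastereomers, both centres erased later) | COC(C(O)c1c(F)cc(F)cc1F)C(=O)c1cc(OC)c(OCC=C)c(CC=C(C)C)c1
F3 | step 7 | 1-[4-(allyloxy)-3-methoxy-5-prenylphenyl]-2-methoxy-3-(2,4,6-trifluorophenyl)propane-1,3-dione | COC(C(=O)c1c(F)cc(F)cc1F)C(=O)c1cc(OC)c(OCC=C)c(CC=C(C)C)c1
F4 | step 8 | 5-fluororesorcinol (purchased) | Oc1cc(O)cc(F)c1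
F5 | step 8 | 1,3-bis(allyloxy)-5-fluorobenzene | C=CCOc1cc(F)cc(OCC=C)c1
F6 | step 8 | 2,4-bis(allyloxy)-6-fluorobenzaldehyde | O=Cc1c(F)cc(OCC=C)cc1OCC=C
F7 | step 8 | 2,4-bis(allyloxy)-6-fluorobenzoic acid | OC(=O)c1c(F)cc(OCC=C)cc1OCC=C
F8 | step 8 | 2,4-bis(allyloxy)-6-fluorobenzoyl chloride | O=C(Cl)c1c(F)cc(OCC=C)cc1OCC=C
F9 | step 8 | lithium enolate of 1-[4-(allyloxy)-3-methoxy-5-prenylphenyl]-3-[2,4-bis(allyloxy)-6-fluorophenyl]-2-methoxypropane-1,3-dione | [Li+].[O-]C(=C(OC)C(=O)c1c(F)cc(OCC=C)cc1OCC=C)c1cc(OC)c(OCC=C)c(CC=C(C)C)c1
F10 | step 3 | 1-(allyloxy)-4-bromo-2-methoxybenzene | COc1cc(Br)ccc1OCC=C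
F11 | step 3 | 2-allyl-4-bromo-6-methoxyphenol | COc1cc(Br)cc(CC=C)c1O
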